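Assumption: 4-chlorobutanal and 3-bromofuran-2(5H)-one are taken as catalogue compounds.

**Retrosynthetic overview** (nonyl acetate numbering: C1 = CH2OAc to C9 = CH2 on the furanone; side chain C1'–C5' on C2)
1. C2'–C3' bond: nickel-catalysed radical cross-electrophile coupling of a primary alkyl halide with (Z)-3-iodo-2-methylprop-2-en-1-ol, itself one step from propargyl alcohol.
2. C9–furanone bond: B-alkyl Suzuki coupling of an allyl terminus with 3-bromofuran-2(5H)-one; the butenolide is the only ring, it is bought intact and no ring is formed in the route.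
3. C6–C7 bond and C6 stereocentre: SOMO α-allylation of an aldehyde (enaminyl radical cation plus allyltrimethylsilane).
4. Key step, C2–C3 bond and C2 stereocentre: enantioselective radical hydroalkylation of hexa-1,5-diene by the enaminyl radical cation of 4-chlorobutanal; the spare vinyl group is later ozonised to the aldehyde used in line 3.
5. The acetate is installed right after the first stereocentre, so no protecting group is needed.

**Route**

Step 1
Reactants: 1 4-chlorobutanal; 2 hexa-1,5-diene
Product: 4 (R)-2-(2-chloroethyl)oct-7-en-1-ol, via α-alkylated aldehyde 3 (not isolated)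
Conditions: 2 (10 equiv), (2R,5R)-5-benzyl-2-tert-butyl-3-methylimidazolidin-4-one·CF3CO2H (20 mol%), [Ir(ppy)2(dtbbpy)]PF6 (1 mol%), 2,4,6-triisopropylbenzenethiol (20 mol%), H2O, DME, blue LEDs, −20 °C; then NaBH4, EtOH, −10 °C
Reagents that add atoms: none
Why: Proposed new method: photoexcited trivalent iridium oxidises the chiral enamine of 1 to a 3π-electron enaminyl radical cation whose (E)-geometry and benzyl shielding leave one face open to the terminal CH2 of 2 (anti-Markovnikov C–C bond, C2 predicted R by this shielding model), the secondary alkyl radical takes a hydrogen atom from the thiol faster than 4-exo or 5-endo closure onto the second alkene, and the aldehyde is reduced in the flask before it can epimerise; the closest known reaction is the photoredox/HAT/enamine enantioselective α-alkylation of aldehydes with styrenes and 1,1-disubstituted olefins, extended here to an unactivated 1-alkene used in tenfold excess.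

Step 2
Reactants: 4 (R)-2-(2-chloroethyl)oct-7-en-1-ol
Product: 5 (R)-2-(2-chloroethyl)oct-7-en-1-yl acetate
Conditions: Ac2O, pyridine, DMAP (5 mol%), CH2Cl2, 0 °C → rt
Reagents that add atoms: acetic anhydride, CC(=O)OC(C)=O
Why: DMAP-catalysed acylation of the only hydroxyl puts the target's acetate in place at once and stops the γ-chloro alcohol from closing to a tetrahydrofuran.

Step 3
Reactants: 5 (R)-2-(2-chloroethyl)oct-7-en-1-yl acetate
Product: 7 (R)-2-(2-chloroethyl)-7-oxoheptyl acetate, via secondary ozonide 6 (not isolated)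
Conditions: O3, CH2Cl2, −78 °C; then PPh3, −78 °C → rt
Reagents that add atoms: ozone, [O-][O+]=O
Why: Ozonolysis with reductive work-up (Criegee mechanism) cleaves the only C=C to the aldehyde and leaves acetate, chloride and the stereocentre untouched.

Step 4
Reactants: 7 (R)-2-(2-chloroethyl)-7-oxoheptyl acetate; 8 allyltrimethylsilane
Product: 10 (2R,6S)-2-(2-chloroethyl)-6-(hydroxymethyl)non-8-en-1-yl acetate, via α-allyl aldehyde 9 (not isolated)
Conditions: 8 (2.5 equiv), (2R,5R)-5-benzyl-2-tert-butyl-3-methylimidazolidin-4-one·CF3CO2H (20 mol%), (NH4)2Ce(NO3)6 (2.0 equiv), NaHCO3 (1.5 equiv), H2O, DME, −20 °C, 24 h; then NaBH4, EtOH, −10 °C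
Reagents that add atoms: none
Why: SOMO-activation α-allylation, in which tetravalent cerium oxidises the enamine of 7 to its radical cation, the allylsilane adds to the face left open by the benzyl group of the same (2R,5R) catalyst (sets C6 as S by catalyst control, independent of the remote C2 centre), loss of the silyl group after a second oxidation gives the allyl group, and in-flask reduction prevents epimerisation.

Step 5
Reactants: 10 (2R,6S)-2-(2-chloroethyl)-6-(hydroxymethyl)non-8-en-1-yl acetate; 11 3-bromofuran-2(5H)-one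
Product: 13 (2R,6S)-2-(2-chloroethyl)-6-(hydroxymethyl)-9-(2-oxo-2,5-dihydrofuran-3-yl)nonyl acetate, via B-alkyl-9-BBN adduct 12 (not isolated)
Conditions: 9-BBN (2.2 equiv), THF, 0 °C → rt; then 11 (1.3 equiv), PdCl2(dppf) (5 mol%), AsPh3 (10 mol%), K3PO4 (3 M aq), DMF, rt
Reagents that add atoms: none
Why: Anti-Markovnikov hydroboration of the terminal alkene (one equivalent of 9-BBN is consumed by the hydroxyl) followed by B-alkyl Suzuki–Miyaura coupling with the activated α-bromoenoate under Johnson-type conditions at room temperature, where the primary chloride, the acetate and both stereocentres are inert.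

Step 6
Reactants: 14 prop-2-yn-1-ol
Product: 16 (Z)-3-iodo-2-methylprop-2-en-1-ol, via alkenylmagnesium alkoxide 15 (not isolated)
Conditions: MeMgBr (2.5 equiv), CuI (10 mol%), THF, −10 °C → rt; then I2, −78 °C → 0 °C
Reagents that add atoms: methylmagnesium bromide, C[Mg]Br; iodine, II
Why: Copper-catalysed anti-carbomagnesiation of the propargylic alkoxide places magnesium cis to CH2O through alkoxide chelation, and iodinolysis with retention gives the Z-iodide as one isomer.

Step 7
Reactants: 13 (2R,6S)-2-(2-chloroethyl)-6-(hydroxymethyl)-9-(2-oxo-2,5-dihydrofuran-3-yl)nonyl acetate; 16 (Z)-3-iodo-2-methylprop-2-en-1-ol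
Product: 18 (2R,6S)-6-(hydroxymethyl)-2-[(3Z)-5-hydroxy-4-methylpent-3-en-1-yl]-9-(2-oxo-2,5-dihydrofuran-3-yl)nonyl acetate, via primary iodide 17 (not isolated)
Conditions: NaI (3 equiv), DMA, 70 °C; then 16 (2 equiv), NiI2 (10 mol%), 4,4'-di-tert-butyl-2,2'-bipyridine (10 mol%), pyridine (10 mol%), Zn dust (3 equiv), DMA, 25 °C
Reagents that add atoms: none
Why: Finkelstein exchange followed by nickel-catalysed reductive cross-electrophile coupling, in which zerovalent nickel adds to the vinyl iodide with retention of the Z geometry, the primary alkyl radical from 17 is captured at nickel faster than it adds to the hindered butenolide, and reductive elimination forms the sp3–sp2 bond under neutral conditions that tolerate the free hydroxyls and the acetate.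

**Compound list**
1 | 4-chlorobutanal | O=CCCCCl | starting material
2 | hexa-1,5-diene | C=CCCC=C | starting material
3 | (R)-2-(2-chloroethyl)oct-7-enal | O=C[C@@H](CCCl)CCCCC=C | intermediate
4 | (R)-2-(2-chloroethyl)oct-7-en-1-ol | OC[C@@H](CCCl)CCCCC=C | intermediate
5 | (R)-2-(2-chloroethyl)oct-7-en-1-yl acetate | CC(=O)OC[C@@H](CCCl)CCCCC=C | intermediate
6 | (2R)-2-(2-chloroethyl)-6-(1,2,4-trioxolan-3-yl)hexyl acetate (secondary ozonide, epimers at the ring carbon) | CC(=O)OC[C@@H](CCCl)CCCCC1OCOO1 | intermediate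
7 | (R)-2-(2-chloroethyl)-7-oxoheptyl acetate | CC(=O)OC[C@@H](CCCl)CCCCC=O | intermediate
8 | allyltrimethylsilane | C=CC[Si](C)(C)C | starting material
9 | (2R,6S)-2-(2-chloroethyl)-6-formylnon-8-en-1-yl acetate | CC(=O)OC[C@@H](CCCl)CCC[C@H](C=O)CC=C | intermediate
10 | (2R,6S)-2-(2-chloroethyl)-6-(hydroxymethyl)non-8-en-1-yl acetate | CC(=O)OC[C@@H](CCCl)CCC[C@H](CO)CC=C | intermediate
11 | 3-bromofuran-2(5H)-one | O=C1OCC=C1Br | starting material
12 | (2R,6R)-9-(9-borabicyclo[3.3.1]nonan-9-yl)-6-{[(9-borabicyclo[3.3.1]nonan-9-yl)oxy]methyl}-2-(2-chloroethyl)nonyl acetate | CC(=O)OC[C@@H](CCCl)CCC[C@H](COB1C2CCCC1CCC2)CCCB1C2CCCC1CCC2 | intermediate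
13 | (2R,6S)-2-(2-chloroethyl)-6-(hydroxymethyl)-9-(2-oxo-2,5-dihydrofuran-3-yl)nonyl acetate | CC(=O)OC[C@@H](CCCl)CCC[C@H](CO)CCCC1=CCOC1=O | intermediate
14 | prop-2-yn-1-ol | C#CCO | starting material
15 | (Z)-bromo{3-[(bromomagnesio)oxy]-2-methylprop-1-en-1-yl}magnesium | C/C(CO[Mg]Br)=C/[Mg]Br | intermediate
16 | (Z)-3-iodo-2-methylprop-2-en-1-ol | OC/C(C)=C\I | intermediate
17 | (2R,6S)-6-(hydroxymethyl)-2-(2-iodoethyl)-9-(2-oxo-2,5-dihydrofuran-3-yl)nonyl acetate | CC(=O)OC[C@@H](CCI)CCC[C@H](CO)CCCC1=CCOC1=O | intermediate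
18 | (2R,6S)-6-(hydroxymethyl)-2-[(3Z)-5-hydroxy-4-methylpent-3-en-1-yl]-9-(2-oxo-2,5-dihydrofuran-3-yl)nonyl acetate | CC(=O)OC[C@@H](CC/C=C(/C)CO)CCC[C@H](CO)CCCC1=CCOC1=O | target

**Totals and risks**

Total: 7 steps. Longest linear sequence: 6 steps (steps 1, 2, 3, 4, 5, 7); step 6 is a one-step branch. The two stereocentres are remote and each is set by catalyst control, so the minor diastereomers (a few percent from each step) will probably travel with the product.

Most likely to fail:

Step 1 (an unactivated 1-alkene may be too slow a partner for the enaminyl radical cation). The fallback sets out from 1 and 8 and comes back at 7. Aldehyde 1 is α-allylated with 8 under the SOMO conditions of step 4 with the same (2R,5R) catalyst to give (R)-2-(2-chloroethyl)pent-4-enal F1, which is reduced in the flask with NaBH4 to (R)-2-(2-chloroethyl)pent-4-en-1-ol F2. Acetylation (Ac2O, pyridine, DMAP) gives (R)-2-(2-chloroethyl)pent-4-en-1-yl acetate F3. Cross-metathesis with but-3-en-1-ol (4 equiv; second-generation Grubbs catalyst, RuCl2(PCy3)(H2IMes)(=CHPh), CH2Cl2, 40 °C) gives (R)-2-(2-chloroethyl)-7-hydroxyhept-4-en-1-yl acetate F4 as an E/Z mixture. Hydrogenation (H2, Pd/C, EtOAc) gives (R)-2-(2-chloroethyl)-7-hydroxyheptyl acetate F5, and Dess–Martin periodinane oxidises it to 7. This replaces the uncertain olefin hydroalkylation with the fully precedented allylsilane reaction at the cost of two extra steps.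

Step 7 (the alkyl radical may add to the butenolide, or the vinyl iodide may dimerise or lose its geometry). The fallback sets out from 16, is joined by 13 and comes back at 18. Alcohol 16 is silylated (TBSCl, imidazole, DMF) to (Z)-tert-butyl[(3-iodo-2-methylprop-2-en-1-yl)oxy]dimethylsilane F8. Iodine–lithium exchange (t-BuLi, Et2O, −78 °C) gives (Z)-[3-(tert-butyldimethylsilyloxy)-2-methylprop-1-en-1-yl]lithium F9, and ZnCl2 converts it to (Z)-[3-(tert-butyldimethylsilyloxy)-2-methylprop-1-en-1-yl]zinc chloride F10 with the geometry retained. A two-electron Negishi coupling of F10 (3 equiv, the first equivalent being spent on the free hydroxyl) with the primary chloride 13 (Pd2(dba)3, tricyclopentylphosphine, N-methylimidazole, THF/NMP, 80 °C) gives (2R,6S)-2-[(3Z)-5-(tert-butyldimethylsilyloxy)-4-methylpent-3-en-1-yl]-6-(hydroxymethyl)-9-(2-oxo-2,5-dihydrofuran-3-yl)nonyl acetate F11. HF·pyridine in THF removes the silyl group without touching the acetate and gives 18.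

Step 5 (the bromobutenolide or the acetate may not survive the aqueous base of the Suzuki coupling). The fallback sets out from 10 and comes back at 13. Alkene 10 and methyl 4-hydroxybut-2-ynoate undergo a ruthenium-catalysed Alder-ene coupling (CpRu(cod)Cl 5 mol%, MeOH, reflux) to give methyl (2Z)-2-[(2E,4S,8R)-9-acetoxy-8-(2-chloroethyl)-4-(hydroxymethyl)non-2-en-1-yl]-4-hydroxybut-2-enoate F6. F6 lactonises in the flask to (2R,6S,7E)-2-(2-chloroethyl)-6-(hydroxymethyl)-9-(2-oxo-2,5-dihydrofuran-3-yl)non-7-en-1-yl acetate F7. Selective hydrogenation of the isolated disubstituted alkene of F7 (H2 1 atm, RhCl(PPh3)3, benzene/EtOH) leaves the butenolide intact and gives 13. This builds the ring from an acyclic alkynoate under neutral conditions instead of coupling a preformed bromobutenolide.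

**Further compounds**
F1 | step 1 | (R)-2-(2-chloroethyl)pent-4-enal | O=C[C@@H](CCCl)CC=C
F2 | step 1 | (R)-2-(2-chloroethyl)pent-4-en-1-ol | OC[C@@H](CCCl)CC=C
F3 | step 1 | (R)-2-(2-chloroethyl)pent-4-en-1-yl acetate | CC(=O)OC[C@@H](CCCl)CC=C
F4 | step 1 | (R)-2-(2-chloroethyl)-7-hydroxyhept-4-en-1-yl acetate (E/Z mixture) | CC(=O)OC[C@@H](CCCl)CC=CCCO
F5 | step 1 | (R)-2-(2-chloroethyl)-7-hydroxyheptyl acetate | CC(=O)OC[C@@H](CCCl)CCCCCO
F6 | step 5 | methyl (2Z)-2-[(2E,4S,8R)-9-acetoxy-8-(2-chloroethyl)-4-(hydroxymethyl)non-2-en-1-yl]-4-hydroxybut-2-enoate | CC(=O)OC[C@@H](CCCl)CCC[C@H](CO)/C=C/C/C(C(=O)OC)=C/CO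
F7 | step 5 | (2R,6S,7E)-2-(2-chloroethyl)-6-(hydroxymethyl)-9-(2-oxo-2,5-dihydrofuran-3-yl)non-7-en-1-yl acetate | CC(=O)OC[C@@H](CCCl)CCC[C@H](CO)/C=C/CC1=CCOC1=O
F8 | step 7 | (Z)-tert-butyl[(3-iodo-2-methylprop-2-en-1-yl)oxy]dimethylsilane | CC(C)(C)[Si](C)(C)OC/C(C)=C\I
F9 | step 7 | (Z)-[3-(tert-butyldimethylsilyloxy)-2-methylprop-1-en-1-yl]lithium | CC(C)(C)[Si](C)(C)OC/C(C)=C\[Li]
F10 | step 7 | (Z)-[3-(tert-butyldimethylsilyloxy)-2-methylprop-1-en-1-yl]zinc chloride | CC(C)(C)[Si](C)(C)OC/C(C)=C\[Zn]Cl
F11 | step 7 | (2R,6S)-2-[(3Z)-5-(tert-butyldimethylsilyloxy)-4-methylpent-3-en-1-yl]-6-(hydroxymethyl)-9-(2-oxo-2,5-dihydrofuran-3-yl)nonyl acetate | CC(=O)OC[C@@H](CC/C=C(/C)CO[Si](C)(C)C(C)(C)C)CCC[C@H](CO)CCCC1=CCOC1=O
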